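**Retrosynthetic overview**
- Target 22 comes from benzoate 20 by hydrogenolysis of all three benzyl groups and protodecarboxylation of the carboxyl that sits at C2 of ring A, para to the C5 hydroxyl.
- Ring A of 20 comes from an Alder–Rickert reaction of cyclohexadiene 10 with ynoate 17, which forms C6–C1 and C3–C2 and expels ethylene. The feature used is that C3(OMe)–C4(benzyl)–C5(OH)–C6(benzyl) of ring A is a 2,4-dibenzylcyclohexane-1,3-dione mono-enol ether in masked form, while C1 (bearing the CH2CH2 bridge) and C2–H come from the alkyne.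
- Diene 10 comes from cyclohexane-1,3-dione by C2 reductive benzylation, O-methylation, kinetic α′-benzylation and silyl dienol ether formation.
- Ynoate 17 comes from 3-methoxybenzyl bromide and lithiated 1-(trimethylsilyl)propyne, followed by desilylation and carboxylation.
- Ring order: the three outer benzene rings are purchased; ring A is the only ring built, in the key step.

Key step: step 8

Remark on the chemistry: the target has no stereogenic element, so the compound given is achiral and no stereocontrol is needed; the stereocentres of intermediates 8 and 18 are racemic and are erased later.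

**Step 1**
Reactants: 1 cyclohexane-1,3-dione; 2 4-(benzyloxy)benzaldehyde
Product: 4 2-[4-(benzyloxy)benzyl]cyclohexane-1,3-dione, via arylidene dione 3 (not isolated)
Conditions: Hantzsch ester (1.05 equiv), L-proline (cat.), CH2Cl2, rt
Reagents that add atoms: none
Why: Organocatalytic reductive Knoevenagel alkylation, in which the arylidene dione is reduced by hydride transfer from the Hantzsch ester faster than it can add a second dione.

**Step 2**
Reactants: 4 2-[4-(benzyloxy)benzyl]cyclohexane-1,3-dione
Product: 5 2-[4-(benzyloxy)benzyl]-3-methoxycyclohex-2-en-1-one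
Conditions: HC(OMe)3, MeOH, p-TsOH (cat.), rt to 50 °C
Reagents that add atoms: trimethyl orthoformate, COC(OC)OC (methanol, CO, as exchanging solvent)
Why: Acid-catalysed enol etherification of a symmetrical 2-substituted 1,3-dione gives the vinylogous ester as a single regioisomer, with the orthoformate taking up the water.

**Step 3**
Reactants: 5 2-[4-(benzyloxy)benzyl]-3-methoxycyclohex-2-en-1-one; 6 4-(benzyloxy)benzyl bromide
Product: 8 2,6-bis[4-(benzyloxy)benzyl]-3-methoxycyclohex-2-en-1-one (racemic), via lithium enolate 7 (not isolated)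
Conditions: LDA (commercial solution, 1.05 equiv), THF, −78 °C; then 6, −78 → 0 °C
Reagents that add atoms: none
Why: Stork–Danheiser kinetic α′-deprotonation of a 3-alkoxyenone and SN2 alkylation of the cross-conjugated enolate with a reactive benzylic bromide; the new C6 stereocentre is racemic and is removed in step 4.

**Step 4**
Reactants: 8 2,6-bis[4-(benzyloxy)benzyl]-3-methoxycyclohex-2-en-1-one
Product: 10 2,4-bis[4-(benzyloxy)benzyl]-1-methoxy-3-(trimethylsilyloxy)cyclohexa-1,3-diene, via lithium dienolate 9 (not isolated)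
Conditions: LDA (commercial solution, 1.2 equiv), THF, −78 °C; TMSCl, −78 °C → rt; pentane, filtration, used crude
Reagents that add atoms: chlorotrimethylsilane, C[Si](C)(C)Cl
Why: A second kinetic α′-deprotonation (as in Stork–Danheiser double alkylation) gives the cross-conjugated dienolate, and O-silylation should deliver the 1-alkoxy-3-silyloxy diene.

**Step 5**
Reactants: 11 3-methoxybenzyl bromide; 12 1-(trimethylsilyl)propyne
Product: 14 [4-(3-methoxyphenyl)but-1-yn-1-yl]trimethylsilane, via lithiated silylpropyne 13 (not isolated)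
Conditions: n-BuLi, THF, −78 → −20 °C; then 11, −78 °C → rt
Reagents that add atoms: none
Why: Propargylic lithiation of the silylpropyne and SN2 benzylation; the bulky silyl group directs alkylation to the propargylic rather than the allenic terminus.

**Step 6**
Reactants: 14 [4-(3-methoxyphenyl)but-1-yn-1-yl]trimethylsilane
Product: 15 1-(but-3-yn-1-yl)-3-methoxybenzene
Conditions: K2CO3 (cat.), MeOH, rt
Reagents that add atoms: none
Why: Methanolysis of the alkynyl C–Si bond (protodesilylation) is routine and leaves the aryl methyl ether untouched.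

**Step 7**
Reactants: 15 1-(but-3-yn-1-yl)-3-methoxybenzene
Product: 17 benzyl 5-(3-methoxyphenyl)pent-2-ynoate, via lithium acetylide 16 (not isolated)
Conditions: n-BuLi, THF, −78 °C; ClCO2Bn, −78 → 0 °C
Reagents that add atoms: benzyl chloroformate, O=C(Cl)OCc1ccccc1
Why: Acylation of a lithium acetylide with a chloroformate is the standard route to alkynoic esters.

**Step 8**
Reactants: 10 2,4-bis[4-(benzyloxy)benzyl]-1-methoxy-3-(trimethylsilyloxy)cyclohexa-1,3-diene; 17 benzyl 5-(3-methoxyphenyl)pent-2-ynoate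
Product: 20 benzyl 3,5-bis[4-(benzyloxy)benzyl]-4-hydroxy-2-methoxy-6-[2-(3-methoxyphenyl)ethyl]benzoate, via bicyclo[2.2.2]octadiene adduct 18 (not isolated), via aryl trimethylsilyl ether 19 (not isolated)
Conditions: 17 (2 equiv), o-dichlorobenzene (concentrated), 175 °C, Ar, ethylene vented; then 1 M HCl, THF, rt
Reagents that add atoms: none
Why: Alder–Rickert reaction: the s-cis-locked 1-methoxy-3-silyloxy diene 10 undergoes a normal-demand, concerted but asynchronous [4+2] cycloaddition with the acetylenic ester 17 to give bicyclo[2.2.2]octadiene 18, which on continued heating loses its saturated two-carbon bridge as ethylene by retro-[4+2], the only cycloreversion that leaves an aromatic ring. The closest known reaction type is the Alder–Rickert benzannulation of 1-alkoxy-3-silyloxycyclohexa-1,3-dienes with propiolic and alkynoic esters to give resorcinol monoethers; here both diene termini are fully substituted and the alkyne is β-alkylated, so a forcing temperature and an excess of 17 are planned. Ring A is closed by intermolecular cycloaddition, with the two σ-bonds C6–C1 and C3–C2 formed together, and not by cyclisation of a tether. The bridgehead stereocentres of 18 form as a racemate and vanish on aromatisation, so no stereocontrol is needed. The selectivity required is orientation: the methoxy and silyloxy donors both raise the HOMO coefficient at the silyl enol ether carbon (the benzylated terminus, future C6), which bonds to the electrophilic β-carbon of 17 that carries the arylethyl chain, so the ester lands at C2, ortho to OMe and para to the silyloxy group. Dilute acid on work-up cleaves the aryl trimethylsilyl ether 19 to phenol 20.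

**Step 9**
Reactants: 20 benzyl 3,5-bis[4-(benzyloxy)benzyl]-4-hydroxy-2-methoxy-6-[2-(3-methoxyphenyl)ethyl]benzoate
Product: 21 4-hydroxy-3,5-bis(4-hydroxybenzyl)-2-methoxy-6-[2-(3-methoxyphenyl)ethyl]benzoic acid
Conditions: H2 (1 atm), 10% Pd/C, EtOAc–MeOH, rt
Reagents that add atoms: none
Why: Catalytic hydrogenolysis cleaves the benzyl ester and both aryl benzyl ethers at their benzylic C–O bonds regardless of the hindrance around the ester, while the diarylmethane C–C bonds and methyl ethers are inert.

**Step 10**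
Reactants: 21 4-hydroxy-3,5-bis(4-hydroxybenzyl)-2-methoxy-6-[2-(3-methoxyphenyl)ethyl]benzoic acid
Product: 22 2,6-bis(4-hydroxybenzyl)-3-methoxy-5-[2-(3-methoxyphenyl)ethyl]phenol (target)
Conditions: 2 M aq. HCl (cat.), 1,4-dioxane, 80 °C, Ar
Reagents that add atoms: none
Why: Acid-promoted protodecarboxylation by ipso-protonation of the carboxyl-bearing carbon, which is para to the hydroxyl and ortho to the methoxy group, followed by loss of CO2 and helped by relief of strain in the hexasubstituted ring.

**Compound list**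
1 | cyclohexane-1,3-dione | O=C1CCCC(=O)C1 | starting material
2 | 4-(benzyloxy)benzaldehyde | O=Cc1ccc(OCc2ccccc2)cc1 | starting material
3 | 2-[4-(benzyloxy)benzylidene]cyclohexane-1,3-dione | O=C1CCCC(=O)C1=Cc1ccc(OCc2ccccc2)cc1 | intermediate
4 | 2-[4-(benzyloxy)benzyl]cyclohexane-1,3-dione | O=C1CCCC(=O)C1Cc1ccc(OCc2ccccc2)cc1 | intermediate
5 | 2-[4-(benzyloxy)benzyl]-3-methoxycyclohex-2-en-1-one | COC1=C(Cc2ccc(OCc3ccccc3)cc2)C(=O)CCC1 | intermediate
6 | 4-(benzyloxy)benzyl bromide | BrCc1ccc(OCc2ccccc2)cc1 | starting material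
7 | kinetic (α′, C6) lithium enolate of 5: lithium 6-[4-(benzyloxy)benzyl]-5-methoxycyclohexa-1,5-dien-1-olate | COC1=C(Cc2ccc(OCc3ccccc3)cc2)C(O[Li])=CCC1 | intermediate
8 | 2,6-bis[4-(benzyloxy)benzyl]-3-methoxycyclohex-2-en-1-one (racemic) | COC1=C(Cc2ccc(OCc3ccccc3)cc2)C(=O)C(Cc2ccc(OCc3ccccc3)cc2)CC1 | intermediate
9 | cross-conjugated lithium dienolate of 8 (O–C1=C6 and C2=C3) | COC1=C(Cc2ccc(OCc3ccccc3)cc2)C(O[Li])=C(Cc2ccc(OCc3ccccc3)cc2)CC1 | intermediate
10 | 2,4-bis[4-(benzyloxy)benzyl]-1-methoxy-3-(trimethylsilyloxy)cyclohexa-1,3-diene | COC1=C(Cc2ccc(OCc3ccccc3)cc2)C(O[Si](C)(C)C)=C(Cc2ccc(OCc3ccccc3)cc2)CC1 | intermediate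
11 | 3-methoxybenzyl bromide | COc1cccc(CBr)c1 | starting material
12 | 1-(trimethylsilyl)propyne | CC#C[Si](C)(C)C | starting material
13 | 3-lithio-1-(trimethylsilyl)propyne | [Li]CC#C[Si](C)(C)C | intermediate
14 | [4-(3-methoxyphenyl)but-1-yn-1-yl]trimethylsilane | COc1cccc(CCC#C[Si](C)(C)C)c1 | intermediate
15 | 1-(but-3-yn-1-yl)-3-methoxybenzene | C#CCCc1cccc(OC)c1 | intermediate
16 | lithium acetylide of 15: [4-(3-methoxyphenyl)but-1-yn-1-yl]lithium | [Li]C#CCCc1cccc(OC)c1 | intermediate
17 | benzyl 5-(3-methoxyphenyl)pent-2-ynoate | O=C(OCc1ccccc1)C#CCCc1cccc(OC)c1 | intermediate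
18 | benzyl 4,6-bis[4-(benzyloxy)benzyl]-1-methoxy-3-[2-(3-methoxyphenyl)ethyl]-5-(trimethylsilyloxy)bicyclo[2.2.2]octa-2,5-diene-2-carboxylate (racemic) | COC12CCC(Cc3ccc(OCc4ccccc4)cc3)(C(O[Si](C)(C)C)=C1Cc1ccc(OCc3ccccc3)cc1)C(CCc1cccc(OC)c1)=C2C(=O)OCc1ccccc1 | intermediate
19 | benzyl 3,5-bis[4-(benzyloxy)benzyl]-2-methoxy-6-[2-(3-methoxyphenyl)ethyl]-4-(trimethylsilyloxy)benzoate | O=C(OCc1ccccc1)c1c(OC)c(Cc2ccc(OCc3ccccc3)cc2)c(O[Si](C)(C)C)c(Cc2ccc(OCc3ccccc3)cc2)c1CCc1cccc(OC)c1 | intermediate
20 | benzyl 3,5-bis[4-(benzyloxy)benzyl]-4-hydroxy-2-methoxy-6-[2-(3-methoxyphenyl)ethyl]benzoate | O=C(OCc1ccccc1)c1c(OC)c(Cc2ccc(OCc3ccccc3)cc2)c(O)c(Cc2ccc(OCc3ccccc3)cc2)c1CCc1cccc(OC)c1 | intermediate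
21 | 4-hydroxy-3,5-bis(4-hydroxybenzyl)-2-methoxy-6-[2-(3-methoxyphenyl)ethyl]benzoic acid | O=C(O)c1c(OC)c(Cc2ccc(O)cc2)c(O)c(Cc2ccc(O)cc2)c1CCc1cccc(OC)c1 | intermediate
22 | 2,6-bis(4-hydroxybenzyl)-3-methoxy-5-[2-(3-methoxyphenyl)ethyl]phenol | COc1cccc(CCc2cc(OC)c(Cc3ccc(O)cc3)c(O)c2Cc2ccc(O)cc2)c1 | target

**Step count**
Total: 10 steps. Longest linear sequence: 7 steps (steps 1–4, 8, 9, 10).

**Steps most likely to fail**

Step 8. Bond formation at two fully substituted diene termini with a β-alkylated ynoate may be too slow, so that desilylation or thermal [1,5]-hydrogen shift of the diene consumes it before cycloaddition. The fallback changes the dienophile class to a formyl-activated alkyne, which should react at a much lower temperature. It sets out from alkyne 15 and diene 10 and returns at acid 21. Alkyne 15 is lithiated (n-BuLi, THF, −78 °C) and formylated with DMF, with quench into aqueous KH2PO4, to give 5-(3-methoxyphenyl)pent-2-ynal F1. F1 and diene 10 are heated in toluene at 80–110 °C; cycloaddition, ethylene loss and dilute HCl work-up should give 3,5-bis[4-(benzyloxy)benzyl]-4-hydroxy-2-methoxy-6-[2-(3-methoxyphenyl)ethyl]benzaldehyde F2. Pinnick oxidation (NaClO2, NaH2PO4, 2-methyl-2-butene, t-BuOH–H2O) should give 3,5-bis[4-(benzyloxy)benzyl]-4-hydroxy-2-methoxy-6-[2-(3-methoxyphenyl)ethyl]benzoic acid F3. Hydrogenolysis of F3 (H2, Pd/C) removes the two benzyl ethers and gives 21.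

Step 4. Enolisation at the hindered tertiary α′-position may be incomplete or be diverted to γ-deprotonation at C4, and the trimethylsilyl dienol ether may hydrolyse on handling. The fallback generates the silyl dienol ether regiospecifically by 1,4-hydrosilylation of an exocyclic enone and uses a sturdier silyl group. It sets out from enone 5 and aldehyde 2 and returns at benzoate 20. The kinetic enolate of 5 (LDA, THF, −78 °C) is added to 2 to give the aldol adduct 2-[4-(benzyloxy)benzyl]-6-{[4-(benzyloxy)phenyl](hydroxy)methyl}-3-methoxycyclohex-2-en-1-one F4 as a diastereomer mixture. Mesylation and elimination (MsCl, Et3N, then DBU) should give (E)-2-[4-(benzyloxy)benzyl]-6-[4-(benzyloxy)benzylidene]-3-methoxycyclohex-2-en-1-one F5. Conjugate hydrosilylation of the s-cis exocyclic enone (Et3SiH, RhCl(PPh3)3 cat., THF, 50 °C), which leaves the deactivated vinylogous ester alone, should give 2,4-bis[4-(benzyloxy)benzyl]-1-methoxy-3-(triethylsilyloxy)cyclohexa-1,3-diene F6. F6 is heated with ynoate 17 as in step 8 and the aryl silyl ether is cleaved with TBAF or dilute HCl to give 20.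

Step 3. Proton transfer between product 8 and unreacted enolate 7 may lead to a second alkylation at C6 and incomplete conversion. The fallback moves the second benzylation to the dione stage. It sets out from dione 4 and bromide 6 and returns at enone 8. The dianion of 4 (LDA, 2.2 equiv, THF–HMPA, −78 → 0 °C) is alkylated at C4 with 6 to give 2,4-bis[4-(benzyloxy)benzyl]cyclohexane-1,3-dione F7. Acid-catalysed enol etherification (HC(OMe)3, MeOH, p-TsOH) should take place mainly at the less hindered carbonyl, remote from the C4 substituent, and give 8 after chromatographic removal of the regioisomeric enol ether.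

**Further compounds**
F1 | step 8 | 5-(3-methoxyphenyl)pent-2-ynal | O=CC#CCCc1cccc(OC)c1
F2 | step 8 | 3,5-bis[4-(benzyloxy)benzyl]-4-hydroxy-2-methoxy-6-[2-(3-methoxyphenyl)ethyl]benzaldehyde | O=Cc1c(OC)c(Cc2ccc(OCc3ccccc3)cc2)c(O)c(Cc2ccc(OCc3ccccc3)cc2)c1CCc1cccc(OC)c1
F3 | step 8 | 3,5-bis[4-(benzyloxy)benzyl]-4-hydroxy-2-methoxy-6-[2-(3-methoxyphenyl)ethyl]benzoic acid | O=C(O)c1c(OC)c(Cc2ccc(OCc3ccccc3)cc2)c(O)c(Cc2ccc(OCc3ccccc3)cc2)c1CCc1cccc(OC)c1
F4 | step 4 | 2-[4-(benzyloxy)benzyl]-6-{[4-(benzyloxy)phenyl](hydroxy)methyl}-3-methoxycyclohex-2-en-1-one (diastereomer mixture, racemic) | COC1=C(Cc2ccc(OCc3ccccc3)cc2)C(=O)C(C(O)c2ccc(OCc3ccccc3)cc2)CC1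
F5 | step 4 | (E)-2-[4-(benzyloxy)benzyl]-6-[4-(benzyloxy)benzylidene]-3-methoxycyclohex-2-en-1-one | COC1=C(Cc2ccc(OCc3ccccc3)cc2)C(=O)/C(=C/c2ccc(OCc3ccccc3)cc2)CC1
F6 | step 4 | 2,4-bis[4-(benzyloxy)benzyl]-1-methoxy-3-(triethylsilyloxy)cyclohexa-1,3-diene | COC1=C(Cc2ccc(OCc3ccccc3)cc2)C(O[Si](CC)(CC)CC)=C(Cc2ccc(OCc3ccccc3)cc2)CC1
F7 | step 3 | 2,4-bis[4-(benzyloxy)benzyl]cyclohexane-1,3-dione (racemic) | O=C1CCC(Cc2ccc(OCc3ccccc3)cc2)C(=O)C1Cc1ccc(OCc2ccccc2)cc1
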